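**Strategy**

Everything rests on cutting the C1–C8a bond of ring B, which turns the naphthazarin core into a 4-aryl-4-hydroxycyclobutenone. The feature used is the 1,4-dione pattern of ring B: C1 and C4 are carbonyl carbons, C2 holds the quaternary carbinol carbon Ca, and ring A carries the same oxygen at C5 and C8, so either carbonyl may derive from the ketene. On heating, the four-membered enone opens to a vinylketene that closes onto the free ortho carbon of the aryl group and builds ring B as its 1,4-diol in one operation. The precursor bears the intact (R)-angeloyloxycyclobutyl unit beside the enone carbonyl and a 2,5-bis(methoxymethoxy)phenyl group on the carbinol carbon.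

Key step: step 7

**Remarks on the chemistry**

- Assumption: the antipode of the salen ligand used in step 1 is the one that a single trial run shows to give the (R)-carbinol; both antipodes are commercial.
- Ring A phenols are masked as methoxymethyl ethers instead of methyl ethers, so that the last step needs only dilute acid and no boron halide meets the tertiary angelate.
- The dichloride is hydrolysed with a silver salt in the cold, not with hot mineral acid, which would threaten the ester and the Z-alkene.
- Ca is (R) in the target by the ranking O > ring-B carbon > CMe2 > CH2; the same ranking and descriptor hold for every intermediate.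
- The carbinol carbon of the four-membered enone forms as both epimers and is drawn without configuration, because the key step flattens it.

**Route**

Step 1
Reactants: 1 2,2-dimethylcyclobutan-1-one; 2 ethynyltrimethylsilane
Product: 5 (R)-1-ethynyl-2,2-dimethylcyclobutan-1-ol, via alkynylzinc reagent 3 (not isolated), via silyl alkynol 4 (not isolated)
Conditions: Me2Zn (3 equiv), 2 (3 equiv), N,N′-bis(3,5-di-tert-butylsalicylidene)cyclohexane-1,2-diamine (one antipode, 20 mol %), PhMe, rt; aq NH4Cl; then K2CO3, MeOH, rt
Reagents that add atoms: none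
Why: Catalytic enantioselective addition of an alkynylzinc to a ketone: the chiral zinc–salen complex binds the strained, electrophilic cyclobutanone and passes the alkynyl group to the face that keeps the quaternary CMe2 flank away from the tert-butyl groups of the ligand, which sets Ca as (R) with the chosen antipode, and carbonate-catalysed methanolysis then cleaves the C–Si bond.

Step 2
Reactants: 5 (R)-1-ethynyl-2,2-dimethylcyclobutan-1-ol; 6 angelic acid
Product: 9 (R)-1-ethynyl-2,2-dimethylcyclobutyl (Z)-2-methylbut-2-enoate, via lithium alkoxide 7 (not isolated), via mixed anhydride 8 (not isolated)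
Conditions: 6, 2,4,6-Cl3C6H2COCl, Et3N, PhMe, rt; separately 5, LiN(SiMe3)2, THF, −78 °C; combine, −78 → 0 °C; aq NH4Cl
Reagents that add atoms: none
Why: O-acylation of a lithium alkoxide by a mixed carboxylic anhydride: the alkoxide attacks the angeloyl carbonyl because the other carbonyl is screened by two ortho chlorines, no nucleophilic amine is present that could turn the Z-alkene into the E-isomer, and the C–O bond at Ca is never broken, so its configuration is kept.

Step 3
Reactants: 9 (R)-1-ethynyl-2,2-dimethylcyclobutyl (Z)-2-methylbut-2-enoate; 10 trichloroacetyl chloride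
Product: 12 (R)-1-(4,4-dichloro-3-oxocyclobut-1-en-1-yl)-2,2-dimethylcyclobutyl (Z)-2-methylbut-2-enoate, via dichloroketene 11 (not isolated)
Conditions: 10 (3 equiv), Zn–Cu couple, Et2O–DME, rt
Reagents that add atoms: none
Why: Thermal [2+2] cycloaddition of a ketene to an alkyne: dichloroketene, freed from 10 by zinc, bonds through its carbonyl carbon to the unsubstituted alkyne carbon, DME ties up ZnCl2 so that allylic chloride shifts stay slow, and the electron-poor alkene of the angelate does not react with this electrophilic ketene.

Step 4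
Reactants: 12 (R)-1-(4,4-dichloro-3-oxocyclobut-1-en-1-yl)-2,2-dimethylcyclobutyl (Z)-2-methylbut-2-enoate
Product: 13 (R)-1-(3,4-dioxocyclobut-1-en-1-yl)-2,2-dimethylcyclobutyl (Z)-2-methylbut-2-enoate
Conditions: AgO2CCF3 (2.2 equiv), acetone–H2O (10:1), 0 °C → rt, dark
Reagents that add atoms: water, O
Why: Silver-assisted SN1 hydrolysis of an allylic geminal dichloride: AgO2CCF3 pulls off chloride to give a chlorine-stabilised cyclobutenyl cation, water adds at the chlorine-bearing carbon and the chlorohydrin loses HCl to give the 1,2-dione, under cold and only weakly acidic conditions that leave the tertiary ester and the Z-alkene alone.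

Step 5
Reactants: 14 hydroquinone
Product: 15 1,4-bis(methoxymethoxy)benzene
Conditions: MOMCl (2.5 equiv), i-Pr2NEt, DMF, 0 °C → rt
Reagents that add atoms: chloromethyl methyl ether (MOMCl), COCCl
Why: Base-mediated O-alkylation of both phenols by the chloromethyl ether (Williamson-type ether synthesis) gives the bis-acetal, whose oxygens direct the lithiation of step 6 and are later removed by dilute acid.

Step 6
Reactants: 13 (R)-1-(3,4-dioxocyclobut-1-en-1-yl)-2,2-dimethylcyclobutyl (Z)-2-methylbut-2-enoate; 15 1,4-bis(methoxymethoxy)benzene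
Product: 17 (R)-1-{3-[2,5-bis(methoxymethoxy)phenyl]-3-hydroxy-4-oxocyclobut-1-en-1-yl}-2,2-dimethylcyclobutyl (Z)-2-methylbut-2-enoate (both epimers at the ring carbinol carbon), via aryllithium 16 (not isolated)
Conditions: 15 (1.2 equiv), n-BuLi (1.1 equiv), THF, 0 °C; then added to 13, THF, −78 °C; AcOH, −78 °C
Reagents that add atoms: none
Why: Directed ortho-lithiation followed by 1,2-addition of an aryllithium to a cyclobutene-1,2-dione: the four ring positions of 15 are equivalent, the aryllithium attacks the less hindered carbonyl (the one next to CH) far faster at −78 °C than the hindered ester, the new carbinol centre forms without control and is erased in step 7, and addition at the other carbonyl would lead to the same diol because ring A is symmetric.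

Step 7
Reactants: 17 (R)-1-{3-[2,5-bis(methoxymethoxy)phenyl]-3-hydroxy-4-oxocyclobut-1-en-1-yl}-2,2-dimethylcyclobutyl (Z)-2-methylbut-2-enoate
Product: 20 (R)-1-[1,4-dihydroxy-5,8-bis(methoxymethoxy)naphthalen-2-yl]-2,2-dimethylcyclobutyl (Z)-2-methylbut-2-enoate, via vinylketene 18 (not isolated), via cyclohexadienone 19 (not isolated)
Conditions: PhMe (degassed, 0.02 M), 110 °C, Ar, 1–2 h (p-xylene, 138 °C, if conversion is slow); crude product kept under Ar and used at once
Reagents that add atoms: none
Why: Heating triggers conrotatory 4π electrocyclic opening of the C1–C4 bond of the cyclobutenone, the hydroxyl turning outward, to give the (E)-vinylketene 18 with the aryl group cis to the ketene; disrotatory 6π electrocyclisation then joins the ketene carbon to the unsubstituted ortho carbon of the aryl ring and the resulting dienone 19 enolises to the naphthalene-1,4-diol. The closest known reaction type is the Moore rearrangement of 4-aryl-4-hydroxycyclobutenones to 1,4-naphthohydroquinones. Ring B is the only ring closed, by a thermally allowed six-electron electrocyclisation that forms the C1–C8a bond of a six-membered ring. No lasting stereocentre is created: the ring carbinol centre and the transient C8a are both flattened on aromatisation, and Ca, a spectator, keeps its (R) configuration. The step needs outward torquoselectivity of the hydroxyl, which its lone-pair donation secures; closure at the free ortho carbon and not at the one bearing OCH2OCH3, since only the former can rearomatise; and opening of the cyclobutenone alone, which holds because the saturated cyclobutane has no π bond and therefore no allowed path at this temperature.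

Step 8
Reactants: 20 (R)-1-[1,4-dihydroxy-5,8-bis(methoxymethoxy)naphthalen-2-yl]-2,2-dimethylcyclobutyl (Z)-2-methylbut-2-enoate
Product: 21 (R)-1-[5,8-bis(methoxymethoxy)-1,4-dioxo-1,4-dihydronaphthalen-2-yl]-2,2-dimethylcyclobutyl (Z)-2-methylbut-2-enoate
Conditions: Ag2O (1.5 equiv), MgSO4, Et2O, rt
Reagents that add atoms: none
Why: Oxidation of a 1,4-naphthalenediol to the para-quinone by Ag2O, a fast two-electron dehydrogenation of an electron-rich hydroquinone that touches neither the acetals nor the ester and removes the free phenol beside the tertiary ester at once.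

Step 9
Reactants: 21 (R)-1-[5,8-bis(methoxymethoxy)-1,4-dioxo-1,4-dihydronaphthalen-2-yl]-2,2-dimethylcyclobutyl (Z)-2-methylbut-2-enoate
Product: 22 (R)-1-(5,8-dihydroxy-1,4-dioxo-1,4-dihydronaphthalen-2-yl)-2,2-dimethylcyclobutyl (Z)-2-methylbut-2-enoate
Conditions: TFA–CH2Cl2–H2O (10:40:1), 0 °C → rt
Reagents that add atoms: none
Why: Acid-catalysed hydrolysis of aryl methoxymethyl acetals, eased by hydrogen bonding of the freed phenols to the peri carbonyls, while the tertiary ester does not ionise because its cation would lie next to the electron-poor quinone ring, so the naphthazarin target results with Ca unchanged.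

**Compound list**

1 | 2,2-dimethylcyclobutan-1-one | CC1(C)CCC1=O | starting material
2 | ethynyltrimethylsilane | C#C[Si](C)(C)C | starting material
3 | methyl[(trimethylsilyl)ethynyl]zinc | C[Zn]C#C[Si](C)(C)C | intermediate
4 | (R)-2,2-dimethyl-1-[(trimethylsilyl)ethynyl]cyclobutan-1-ol | O[C@]1(C#C[Si](C)(C)C)CCC1(C)C | intermediate
5 | (R)-1-ethynyl-2,2-dimethylcyclobutan-1-ol | O[C@]1(C#C)CCC1(C)C | intermediate
6 | angelic acid, (Z)-2-methylbut-2-enoic acid | C/C=C(/C)C(=O)O | starting material
7 | lithium (R)-1-ethynyl-2,2-dimethylcyclobutan-1-olate | [Li+].[O-][C@]1(C#C)CCC1(C)C | intermediate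
8 | (Z)-2-methylbut-2-enoic 2,4,6-trichlorobenzoic anhydride | C/C=C(/C)C(=O)OC(=O)c1c(Cl)cc(Cl)cc1Cl | intermediate
9 | (R)-1-ethynyl-2,2-dimethylcyclobutyl (Z)-2-methylbut-2-enoate | C/C=C(/C)C(=O)O[C@]1(C#C)CCC1(C)C | intermediate
10 | trichloroacetyl chloride | ClC(Cl)(Cl)C(Cl)=O | starting material
11 | dichloroketene | ClC(Cl)=C=O | intermediate
12 | (R)-1-(4,4-dichloro-3-oxocyclobut-1-en-1-yl)-2,2-dimethylcyclobutyl (Z)-2-methylbut-2-enoate | C/C=C(/C)C(=O)O[C@]1(C2=CC(=O)C2(Cl)Cl)CCC1(C)C | intermediate
13 | (R)-1-(3,4-dioxocyclobut-1-en-1-yl)-2,2-dimethylcyclobutyl (Z)-2-methylbut-2-enoate | C/C=C(/C)C(=O)O[C@]1(C2=CC(=O)C2=O)CCC1(C)C | intermediate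
14 | hydroquinone (benzene-1,4-diol) | Oc1ccc(O)cc1 | starting material
15 | 1,4-bis(methoxymethoxy)benzene | COCOc1ccc(OCOC)cc1 | intermediate
16 | [2,5-bis(methoxymethoxy)phenyl]lithium | [Li]c1cc(OCOC)ccc1OCOC | intermediate
17 | (R)-1-{3-[2,5-bis(methoxymethoxy)phenyl]-3-hydroxy-4-oxocyclobut-1-en-1-yl}-2,2-dimethylcyclobutyl (Z)-2-methylbut-2-enoate, both epimers at the ring carbinol carbon | C/C=C(/C)C(=O)O[C@]1(C2=CC(O)(c3cc(OCOC)ccc3OCOC)C2=O)CCC1(C)C | intermediate
18 | (R)-1-{(3E)-4-[2,5-bis(methoxymethoxy)phenyl]-4-hydroxy-1-oxobuta-1,3-dien-2-yl}-2,2-dimethylcyclobutyl (Z)-2-methylbut-2-enoate | C/C=C(/C)C(=O)O[C@]1(C(=C=O)/C=C(/O)c2cc(OCOC)ccc2OCOC)CCC1(C)C | intermediate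
19 | (R)-1-[4-hydroxy-5,8-bis(methoxymethoxy)-1-oxo-1,8a-dihydronaphthalen-2-yl]-2,2-dimethylcyclobutyl (Z)-2-methylbut-2-enoate, C8a unassigned | C/C=C(/C)C(=O)O[C@]1(C2=CC(O)=C3C(OCOC)=CC=C(OCOC)C3C2=O)CCC1(C)C | intermediate
20 | (R)-1-[1,4-dihydroxy-5,8-bis(methoxymethoxy)naphthalen-2-yl]-2,2-dimethylcyclobutyl (Z)-2-methylbut-2-enoate | C/C=C(/C)C(=O)O[C@]1(c2cc(O)c3c(OCOC)ccc(OCOC)c3c2O)CCC1(C)C | intermediate
21 | (R)-1-[5,8-bis(methoxymethoxy)-1,4-dioxo-1,4-dihydronaphthalen-2-yl]-2,2-dimethylcyclobutyl (Z)-2-methylbut-2-enoate | C/C=C(/C)C(=O)O[C@]1(C2=CC(=O)c3c(OCOC)ccc(OCOC)c3C2=O)CCC1(C)C | intermediate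
22 | (R)-1-(5,8-dihydroxy-1,4-dioxo-1,4-dihydronaphthalen-2-yl)-2,2-dimethylcyclobutyl (Z)-2-methylbut-2-enoate | C/C=C(/C)C(=O)O[C@]1(C2=CC(=O)c3c(O)ccc(O)c3C2=O)CCC1(C)C | target

**Step count**

Total steps: 9. Longest linear sequence: 8 steps (1 → 5 → 9 → 12 → 13 → 17 → 20 → 21 → 22, that is steps 1–4 and 6–9); step 5 is a one-step branch.

**Steps most likely to fail**

1. Step 7 (key step). Once the electron-rich naphthalenediol has formed, the tertiary ester beside a free phenol may be lost by thermal elimination of angelic acid (quinone-methide pathway) or by acyl shift to the phenol oxygen. Some inward rotation of the hydroxyl would also divert the ketene into lactonisation. Fallback, setting out from 9 and 16 and coming back at 21: ring B is built instead by Dötz benzannulation at lower temperature. Aryllithium 16 is added to Cr(CO)6 in Et2O to give the lithium acylchromate F1, which Me3OBF4 methylates on oxygen to the methoxycarbene complex F2. Warming F2 with alkyne 9 in THF at about 50 °C should insert the alkyne and one CO and give the 4-methoxy-1-naphthol F3, with the bulky alkyne substituent next to the new phenol. Oxidation of crude F3 with (NH4)2Ce(NO3)6 in aqueous MeCN at 0 °C should then give quinone 21.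

2. Step 4. Chloride may migrate to the allylic position before water arrives, the cation may be captured at the carbon remote from chlorine, or the acid released may isomerise the angelate from Z to E. Fallback, setting out from 12 and coming back at 17: the order of events is reversed. Aryllithium 16 is added at −78 °C to the ketone of 12 to give the dichloro carbinol F4. Its geminal dichloride is no longer flanked by a carbonyl group, so silver-assisted hydrolysis (AgO2CCF3, wet acetone, 0 °C) should be easier; it unveils the enone carbonyl and gives 17 with unambiguous regiochemistry.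

3. Step 1. Facial discrimination between the CH2 and CMe2 flanks of the small ketone may be too weak, leaving enantiomeric purity too low to carry forward. Fallback, setting out from 1 and coming back at 9: resolution replaces catalysis. HC≡CMgBr in THF adds to 1 to give the racemic alkynol F5, which is acylated as in step 2 to the racemic ester F6. Preparative chromatography on a chiral stationary phase then separates 9 from its discarded enantiomer, the (S)-ester F7.

**Further compounds**

F1 | step 7 | lithium pentacarbonyl{[2,5-bis(methoxymethoxy)phenyl](oxido)methylidene}chromate | [Li+].[O-]C(c1cc(OCOC)ccc1OCOC)=[Cr](=C=O)(=C=O)(=C=O)(=C=O)=C=O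
F2 | step 7 | pentacarbonyl{[2,5-bis(methoxymethoxy)phenyl](methoxy)methylidene}chromium | COC(c1cc(OCOC)ccc1OCOC)=[Cr](=C=O)(=C=O)(=C=O)(=C=O)=C=O
F3 | step 7 | (R)-1-[1-hydroxy-4-methoxy-5,8-bis(methoxymethoxy)naphthalen-2-yl]-2,2-dimethylcyclobutyl (Z)-2-methylbut-2-enoate | C/C=C(/C)C(=O)O[C@]1(c2cc(OC)c3c(OCOC)ccc(OCOC)c3c2O)CCC1(C)C
F4 | step 4 | (R)-1-{3-[2,5-bis(methoxymethoxy)phenyl]-4,4-dichloro-3-hydroxycyclobut-1-en-1-yl}-2,2-dimethylcyclobutyl (Z)-2-methylbut-2-enoate, both carbinol epimers | C/C=C(/C)C(=O)O[C@]1(C2=CC(O)(c3cc(OCOC)ccc3OCOC)C2(Cl)Cl)CCC1(C)C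
F5 | step 1 | rac-1-ethynyl-2,2-dimethylcyclobutan-1-ol | OC1(C#C)CCC1(C)C
F6 | step 1 | rac-1-ethynyl-2,2-dimethylcyclobutyl (Z)-2-methylbut-2-enoate | C/C=C(/C)C(=O)OC1(C#C)CCC1(C)C
F7 | step 1 | (S)-1-ethynyl-2,2-dimethylcyclobutyl (Z)-2-methylbut-2-enoate | C/C=C(/C)C(=O)O[C@@]1(C#C)CCC1(C)C
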